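6.20 M·d is the number to hold in this flask: the charge of substrate multiplied by the time, which I call the charge clock.

| flask | substrate | remark | time |
|---|---|---|---|
| noon | 0.87 M | run made earlier |  |
| summer | 1.4 M | run made earlier |  |
| flask | 0.62 M |  | 10 d |

- noon (time / d: homo dimer / %, target / %, substrate / %): 0.333: 46.0, 8.5, 42.2; 0.833: 62.3, 10.6, 22.8; 1.67: 71.2, 9.8, 15.9; 2.50: 76.2, 8.6, 13.0; 4.00: 83.0, 6.9, 9.6; 5.00: 85.8, 4.1, 7.9; 6.00: 87.5, 4.1, 7.3
- summer (time / d: homo dimer / %, target / %, substrate / %): 0.333: 58.4, 7.4, 31.8; 0.833: 71.3, 7.3, 17.0; 1.67: 79.4, 7.8, 10.2; 2.50: 83.7, 6.1, 8.7; 4.00: 88.1, 4.2, 7.1; 5.00: 89.8, 3.2, 5.4; 6.00: 91.1, 2.9, 4.2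

(standard deviation of a reading: 0.5 percentage points)

- percent here means substrate units held: one homo dimer counts as two
- the analysis behind the earlier runs scatters by 0.5 percentage points, standard deviation

- homo dimer present at 10 d, in percent of the substrate charged
- target present at 10 d, in percent of the substrate charged
- substrate present at 10 d, in percent of the substrate charged

If two substrates pair up in a second-order loss, the daily fall of the fraction left, divided by the charge, depends on that fraction. Time then drops out of that loss in favour of the clock, and I take it that runs at equal clock stand alike. You can test both parts on the earlier runs.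

Inverse of the fraction of substrate left, less one, over the clock, at the first reading:
noon 4.73 M⁻¹ d⁻¹, summer 4.60 M⁻¹ d⁻¹

Noon at 4.00 d (clock 3.48 M·d) against summer at 2.50 d (clock 3.50 M·d):
homo dimer 83.0 % and 83.7 %; target 6.9 % and 6.1 %; substrate 9.6 % and 8.7 %

The substrate gap is 0.9 percentage points against a scatter of 0.5 points per reading, so on these readings two runs at equal clock match to about that gap.

The noon run looks nearly the same as your flask and ended at 87.5 % homo dimer. But noon stopped at 6.00 d, with a clock of 5.22 M·d, less than this flask's, so this flask ends further on despite its lower charge. The summer run reaches this flask's clock at 4.43 d, between two readings, and interpolating there gives my reckoning: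

homo dimer 88.8 %, target 3.77 %, substrate 6.37 %

The forecast, holding that “homo dimer forms from two substrates”, gives homo dimer 89 %, target 3.8 % and substrate 6.2 %, the last lower than mine.

The flask gives homo dimer 89.0 %, target 3.47 % and substrate 6.42 %.

    substrate ⇌ target (K = 0.490, k = 2.90 × 10⁻⁴ min⁻¹)
    target ⇌ isomer of the product (K = 0.330, k = 0.0120 min⁻¹)
    isomer of the product ⇌ substrate (k = 0.00100 min⁻¹)
    2 substrate → homo dimer (k = 0.00130 M⁻¹ min⁻¹)

At a clock of 6.20 M·d this flask's target lies 0.30 points below my reckoned value. The same flask read at 2.5 d, clock 1.55 M·d, holds homo dimer 70.9 %, target 9.89 % and substrate 15.9 %, beside the noon readings at 1.67 d, clock 1.45 M·d, of 71.2 %, 9.8 % and 15.9 %. This flask is not at rest at 10 d. At 100 d, ten times the time, homo dimer has climbed from 89.0 % to 98.8 %, target has fallen to 0.355 %, and substrate to 0.717 %.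

The earlier runs and the new flask were generated by integration from invented constants; noise was put on by code.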